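If each mole per litre of starting material costs a constant time plus a time that falls with its charge, two runs are enough to count the turnovers of a third flask.

| setting | summer | noon | flask |
|---|---|---|---|
| starting material | 0.50 M (fed, over 20 s) | 2 M (fed, over 20 s) | 1.0 M (fed, over 20 s) |
| solid reagent | 1.1 M | 1.1 M | 1.10 M |
| remark | run made earlier; the fed solution adds 0.20 times the starting volume | run made earlier; the fed solution adds 0.20 times the starting volume | the fed solution adds 0.20 times the starting volume |
| time |  |  | 5.0 min |

| run | time / min | intermediate A / % | starting material / % |
|---|---|---|---|
| summer | 1.33 | 3.7 | 91.4 |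
| summer | 2.50 | 9.2 | 76.0 |
| summer | 4.00 | 17.9 | 56.0 |
| summer | 5.00 | 22.9 | 42.5 |
| summer | 6.00 | 27.6 | 32.9 |
| noon | 0.500 | 0.2 | 99.3 |
| noon | 0.833 | 1.7 | 98.4 |
| noon | 1.50 | 3.3 | 93.0 |
| noon | 3.00 | 7.1 | 83.4 |
| noon | 6.00 | 14.7 | 63.8 |

(scatter of a reading: 0.5 percentage points)

- charges are per starting volume, the dose included; the dosed solution carries all of it
- as a solid, counted per litre of solution: solid reagent
- candidate steps: solid reagent <-> coupling partner; starting material + coupling partner -> intermediate B; starting material + coupling partner -> intermediate A; intermediate B <-> intermediate D; intermediate A -> product; intermediate B <-> intermediate C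
- at the start none of the solid reagent is in solution

- amount of intermediate A in the flask at 5.0 min, in percent of the starting material charged
- amount of starting material in the flask at 5.0 min, in percent of the starting material charged
- amount of intermediate B in the flask at 5.0 min, in percent of the starting material charged

After the early readings, starting material falls steadily: 0.0616 M min⁻¹ in the summer run and 0.131 M min⁻¹ in the noon run. But the noon run has 4.00 times the charge and runs just 2.13 times as fast.

The minutes per mole per litre turned over are taken to add like resistances in series: a constant plus a part falling as one over the charge. That places the reciprocal pace of this flask a fraction 0.333 of the way from the noon value to the summer value. So this flask's turnover pace, the moles per litre of starting material turned over per minute, is 0.0951 M min⁻¹.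

Read back along the summer line, the lag is 0.551 min. Taking the same lag, the flask turns over 0.423 M by 5.0 min, which leaves 57.7% of its starting material. The forecast differs slightly, with 56% of starting material, 18% of intermediate A and 10% of intermediate B, holding that “the order is well below one and the reaction is partly dissolution-limited”.

The flask gives 55.5% of starting material, 18.3% of intermediate A and 6.88% of intermediate B. At that moment 41.3% of the solid reagent is undissolved.

    solid reagent ⇌ coupling partner, rate k1*(cs1 - [coupling partner]) while solid is left; crystals form when [coupling partner] > cs1 (solubility = 0.730 M, k = 0.00293 s⁻¹)
    starting material + coupling partner → intermediate B (k = 0.00967 L mol⁻¹ s⁻¹)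
    starting material + coupling partner → intermediate A (k = 0.00768 L mol⁻¹ s⁻¹)
    intermediate B ⇌ intermediate D (K = 42.0, k = 0.0132 s⁻¹)
    intermediate A → product (k = 5.48 × 10⁻⁴ s⁻¹)
    intermediate B ⇌ intermediate C (K = 0.595, k = 6.54 × 10⁻⁴ s⁻¹)

The flask has turned over 0.445 M, a pace after the lag of 0.100 M min⁻¹ against the reckoned 0.0951 M min⁻¹. For a neighbour flask with 2.5 M of starting material, the same two parts, carried on from that reckoned pace and the noon pace, give 0.141 M min⁻¹. That reckons 74.9% left at 5.0 min, and the neighbour holds 75.0%.

The earlier runs and the new flask are calculated from invented constants, noise included.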